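**Retrosynthetic overview**
1. The strategy rests on the monosubstituted maleic anhydride ring: ring carbon C16 carries only H and ring carbon C15 carries the chain (C1 = carboxyl carbon, chain to C14). C16 with its carbonyl is a glyoxylate two-carbon unit; C15 with its carbonyl is the α-carbon and carbonyl of a long-chain aldehyde.
2. Anhydride 20 comes from oxidation of 5-hydroxybutenolide 19, which is cut at C15=C16 and the ring C–O bond into aldehyde acid 15 and glyoxylic acid 16. This is the only ring; it is closed in step 7 and adjusted in step 8.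
3. Aldehyde acid 15 is cut at C3–C4: SN2 opening of (R)-β-butyrolactone 12 by a C4 Grignard reagent sets C3.
4. The two Z trisubstituted alkenes come from two syn-carbocuprations of propyne, each trapped with ethylene oxide, starting from the Grignard reagent of bromoacetal 1 (C12–C15 plus the masked aldehyde carbon).

Key step: step 7

Remark: glyoxylic acid is used as its commercial monohydrate and is drawn as the free aldehyde; the lactol carbon of 19 forms as both epimers and becomes a carbonyl in step 8, so no control is sought there.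

**Route**

Step 1
Reactants: 1 2-(4-bromobutyl)-1,3-dioxolane; 2 propyne; 3 ethylene oxide
Product: 6 (3Z)-8-(1,3-dioxolan-2-yl)-4-methyloct-3-en-1-ol, via Grignard reagent 4 (not isolated), via vinylcopper 5 (not isolated)
Conditions: Mg, Et2O; CuBr·SMe2 (1 equiv), Et2O/Me2S, −45 °C; propyne, −25 °C; 1-lithiopent-1-yne, HMPA, then ethylene oxide, −78 → −20 °C; aq NH4Cl
Reagents that add atoms: none
Why: Normant carbocupration: the alkylcopper from 4 adds syn across propyne with the alkyl group on the internal carbon, and vinylcopper 5, activated as a mixed alkynyl cuprate, opens ethylene oxide with retention of alkene geometry, so the chain ends up cis across the future C10=C11 bond (Z).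

Step 2
Reactants: 6 (3Z)-8-(1,3-dioxolan-2-yl)-4-methyloct-3-en-1-ol
Product: 7 2-[(5Z)-8-bromo-5-methyloct-5-en-1-yl]-1,3-dioxolane
Conditions: CBr4, PPh3, 2,6-lutidine (buffer), CH2Cl2, 0 °C
Reagents that add atoms: tetrabromomethane, BrC(Br)(Br)Br
Why: Appel reaction: SN2 displacement of the alkoxyphosphonium of a primary alcohol by bromide under buffered, near-neutral conditions, which should leave the dioxolane and the alkene geometry intact.

Step 3
Reactants: 7 2-[(5Z)-8-bromo-5-methyloct-5-en-1-yl]-1,3-dioxolane; 2 propyne; 3 ethylene oxide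
Product: 10 (3Z,7Z)-12-(1,3-dioxolan-2-yl)-4,8-dimethyldodeca-3,7-dien-1-ol, via Grignard reagent 8 (not isolated), via vinylcopper 9 (not isolated)
Conditions: Mg, Et2O; CuBr·SMe2 (1 equiv), Et2O/Me2S, −45 °C; propyne, −25 °C; 1-lithiopent-1-yne, HMPA, then ethylene oxide, −78 → −20 °C; aq NH4Cl
Reagents that add atoms: none
Why: A second Normant carbocupration with ethylene oxide trapping, in which the syn addition of the homoallylic alkylcopper to propyne sets the future C6=C7 bond as Z while the existing Z alkene is not involved.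

Step 4
Reactants: 10 (3Z,7Z)-12-(1,3-dioxolan-2-yl)-4,8-dimethyldodeca-3,7-dien-1-ol
Product: 11 2-[(5Z,9Z)-12-bromo-5,9-dimethyldodeca-5,9-dien-1-yl]-1,3-dioxolane
Conditions: CBr4, PPh3, 2,6-lutidine (buffer), CH2Cl2, 0 °C
Reagents that add atoms: tetrabromomethane, BrC(Br)(Br)Br
Why: Appel reaction on a primary homoallylic alcohol, as in step 2, with the acetal and both alkenes as spectators.

Step 5
Reactants: 11 2-[(5Z,9Z)-12-bromo-5,9-dimethyldodeca-5,9-dien-1-yl]-1,3-dioxolane; 12 (R)-4-methyloxetan-2-one
Product: 14 (3R,6Z,10Z)-15-(1,3-dioxolan-2-yl)-3,7,11-trimethylpentadeca-6,10-dienoic acid, via Grignard reagent 13 (not isolated)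
Conditions: Mg, THF; slow addition to 12 (1.3 equiv) and CuBr·SMe2 (10 mol %), THF/Me2S, −30 → 0 °C; cold dilute HCl to pH 3
Reagents that add atoms: none
Why: Copper-catalysed Grignard opening of a β-lactone by SN2 attack at the β-carbon (alkyl–oxygen cleavage) with inversion, which turns the (R)-lactone into the (3R) acid (the descriptor stays R only because the priority order changes) and delivers the free carboxylic acid directly.

Step 6
Reactants: 14 (3R,6Z,10Z)-15-(1,3-dioxolan-2-yl)-3,7,11-trimethylpentadeca-6,10-dienoic acid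
Product: 15 (3R,6Z,10Z)-3,7,11-trimethyl-16-oxohexadeca-6,10-dienoic acid
Conditions: 1 M aq HCl/THF, rt
Reagents that add atoms: water, O
Why: Acid-catalysed acetal hydrolysis; dilute acid at room temperature should not protonate the isolated trisubstituted alkenes, and C3 is not enolisable.

Step 7
Reactants: 15 (3R,6Z,10Z)-3,7,11-trimethyl-16-oxohexadeca-6,10-dienoic acid; 16 glyoxylic acid
Product: 19 (3R,6Z,10Z)-14-(2-hydroxy-5-oxo-2,5-dihydrofuran-3-yl)-3,7,11-trimethyltetradeca-6,10-dienoic acid (both lactol epimers), via morpholine enamine 17 (not isolated), via cis-formylacrylic acid 18 (not isolated)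
Conditions: glyoxylic acid monohydrate (1.5 equiv), morpholine hydrochloride (1.1 equiv), dioxane/H2O, rt then reflux
Reagents that add atoms: none
Why: Morpholine hydrochloride converts the aldehyde of 15 into enamine 17, whose nucleophilic carbon C15 adds to the formyl carbon of glyoxylic acid; loss of water and hydrolysis of the iminium give the β-formylacrylic acid 18 as an alkene mixture, which forms the C15=C16 bond. The closest known reaction is the amine-salt-mediated aldol condensation of enolisable aldehydes with glyoxylic acid that gives 4-alkyl-5-hydroxyfuran-2(5H)-ones. The five-membered ring closes by 5-exo-trig addition of the carboxyl oxygen on the C16 side to the formyl carbon (new C–O bond); only the isomer with carboxyl and formyl cis can do this, and the trans isomer equilibrates by reversible conjugate addition of morpholine, so the mixture should drain into the lactol. The lactol carbon is the only new stereocentre, is not controlled (ring–chain tautomerism gives both epimers) and is oxidised to a carbonyl in step 8. The selectivity needed is cross- over self-condensation, secured because glyoxylic acid is non-enolisable, more electrophilic than an aliphatic aldehyde and used in excess, while 15 has a single enolisable CH2 next to the aldehyde; the C1 acid, the C3 centre and the two Z alkenes should not be touched by the weakly acidic medium.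

Step 8
Reactants: 19 (3R,6Z,10Z)-14-(2-hydroxy-5-oxo-2,5-dihydrofuran-3-yl)-3,7,11-trimethyltetradeca-6,10-dienoic acid (both lactol epimers)
Product: 20 (3R,6Z,10Z)-14-(2,5-dioxo-2,5-dihydrofuran-3-yl)-3,7,11-trimethyltetradeca-6,10-dienoic acid
Conditions: Dess–Martin periodinane, CH2Cl2, rt; non-basic work-up (filtration through silica)
Reagents that add atoms: none
Why: Dess–Martin oxidation of the lactol hydroxyl to a carbonyl converts both epimers into the one cyclic anhydride, and it should leave the free acid and the trisubstituted alkenes alone; avoiding aqueous base keeps the anhydride closed.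

**Compound list**
1 | 2-(4-bromobutyl)-1,3-dioxolane | BrCCCCC1OCCO1 | starting material
2 | propyne | CC#C | starting material
3 | ethylene oxide (oxirane) | C1CO1 | starting material
4 | [4-(1,3-dioxolan-2-yl)butyl]magnesium bromide | Br[Mg]CCCCC1OCCO1 | intermediate
5 | [(1Z)-6-(1,3-dioxolan-2-yl)-2-methylhex-1-en-1-yl]copper | [Cu]/C=C(/C)CCCCC1OCCO1 | intermediate
6 | (3Z)-8-(1,3-dioxolan-2-yl)-4-methyloct-3-en-1-ol | OCC/C=C(/C)CCCCC1OCCO1 | intermediate
7 | 2-[(5Z)-8-bromo-5-methyloct-5-en-1-yl]-1,3-dioxolane | BrCC/C=C(/C)CCCCC1OCCO1 | intermediate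
8 | [(3Z)-8-(1,3-dioxolan-2-yl)-4-methyloct-3-en-1-yl]magnesium bromide | Br[Mg]CC/C=C(/C)CCCCC1OCCO1 | intermediate
9 | [(1Z,5Z)-10-(1,3-dioxolan-2-yl)-2,6-dimethyldeca-1,5-dien-1-yl]copper | [Cu]/C=C(/C)CC/C=C(/C)CCCCC1OCCO1 | intermediate
10 | (3Z,7Z)-12-(1,3-dioxolan-2-yl)-4,8-dimethyldodeca-3,7-dien-1-ol | OCC/C=C(/C)CC/C=C(/C)CCCCC1OCCO1 | intermediate
11 | 2-[(5Z,9Z)-12-bromo-5,9-dimethyldodeca-5,9-dien-1-yl]-1,3-dioxolane | BrCC/C=C(/C)CC/C=C(/C)CCCCC1OCCO1 | intermediate
12 | (R)-4-methyloxetan-2-one | C[C@@H]1CC(=O)O1 | starting material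
13 | [(3Z,7Z)-12-(1,3-dioxolan-2-yl)-4,8-dimethyldodeca-3,7-dien-1-yl]magnesium bromide | Br[Mg]CC/C=C(/C)CC/C=C(/C)CCCCC1OCCO1 | intermediate
14 | (3R,6Z,10Z)-15-(1,3-dioxolan-2-yl)-3,7,11-trimethylpentadeca-6,10-dienoic acid | C/C(=C/CC[C@@H](C)CC(=O)O)CC/C=C(/C)CCCCC1OCCO1 | intermediate
15 | (3R,6Z,10Z)-3,7,11-trimethyl-16-oxohexadeca-6,10-dienoic acid | C/C(=C/CC[C@@H](C)CC(=O)O)CC/C=C(/C)CCCCC=O | intermediate
16 | glyoxylic acid | O=CC(=O)O | starting material
17 | (3R,6Z,10Z,15E)-3,7,11-trimethyl-16-(morpholin-4-yl)hexadeca-6,10,15-trienoic acid | C/C(=C/CC[C@@H](C)CC(=O)O)CC/C=C(/C)CCC/C=C/N1CCOCC1 | intermediate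
18 | (2Z,7Z,11Z,15R)-3-formyl-7,11,15-trimethylheptadeca-2,7,11-trienedioic acid | C/C(=C/CC[C@@H](C)CC(=O)O)CC/C=C(/C)CCC/C(C=O)=C/C(=O)O | intermediate
19 | (3R,6Z,10Z)-14-(2-hydroxy-5-oxo-2,5-dihydrofuran-3-yl)-3,7,11-trimethyltetradeca-6,10-dienoic acid (both lactol epimers) | C/C(=C/CC[C@@H](C)CC(=O)O)CC/C=C(/C)CCCC1=CC(=O)OC1O | intermediate
20 | (3R,6Z,10Z)-14-(2,5-dioxo-2,5-dihydrofuran-3-yl)-3,7,11-trimethyltetradeca-6,10-dienoic acid | C/C(=C/CC[C@@H](C)CC(=O)O)CC/C=C(/C)CCCC1=CC(=O)OC1=O | target

**Step count**
Total steps: 8. Longest linear sequence: 8 steps (1 → 20).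

**Steps most likely to fail**

First, step 7. Self-aldol condensation of the aldehyde may compete during the long heating, the trans alkene isomer may equilibrate too slowly so that ring closure stalls, or the hot acidic medium may start to isomerise the trisubstituted alkenes. The fallback sets out from 15 and separates C–C bond formation from ring closure. An L-proline-catalysed cross-aldol addition of 15 to ethyl glyoxylate (toluene solution, MeCN, rt) would give the β-hydroxy aldehyde ester (3R,6Z,10Z)-17-ethoxy-15-formyl-16-hydroxy-3,7,11-trimethyl-17-oxoheptadeca-6,10-dienoic acid F1 as a diastereomer mixture. Brief warming of F1 with 2 M aqueous HCl in dioxane would dehydrate it, hydrolyse the ethyl ester and close the lactol, which comes back to the route at 19.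

Second, step 5. The organomagnesium may attack the lactone carbonyl (acyl–oxygen cleavage) or deprotonate the lactone with β-elimination to crotonate, in competition with the copper-mediated opening at the β-carbon. The fallback sets out from 11 through Grignard reagent 13 and builds C3 by auxiliary-controlled conjugate addition. The crotonyl imide (4R)-3-[(2E)-but-2-enoyl]-4-phenyloxazolidin-2-one F2 would be prepared from (R)-4-phenyloxazolidin-2-one, n-BuLi and (E)-but-2-enoyl chloride. Addition of 13 with CuBr·SMe2 in THF/Me2S at −40 → −10 °C should occur on the chelated syn-s-cis imide from the face away from the phenyl group. This would give (4R)-3-[(3R,6Z,10Z)-15-(1,3-dioxolan-2-yl)-3,7,11-trimethylpentadeca-6,10-dienoyl]-4-phenyloxazolidin-2-one F3. Cleavage with LiOH/H2O2 in THF/H2O at 0 °C comes back to the route at 14.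

Third, step 3. The homoallylic Grignard reagent may form incompletely or undergo Wurtz coupling, the alkylcopper may decompose before it adds to propyne, or the vinylcopper may be protonated before it opens the epoxide. The fallback sets out from 7 and makes the Z alkene by directed methylmetalation of an alkyne. Alkylation of but-3-yn-1-ol (n-BuLi, 2 equiv, THF/DMPU, −78 °C → rt) with 7 would give (7Z)-12-(1,3-dioxolan-2-yl)-8-methyldodec-7-en-3-yn-1-ol F4. An alkoxide-directed syn-methylmagnesiation (MeMgBr in excess, Fe(acac)3 catalyst, THF, 0 °C; aq NH4Cl) should place the methyl group on the alkyne carbon distal to the hydroxyl and hydrogen on the proximal one. This comes back to the route at 10 with the same Z geometry.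

**Further compounds**
F1 | step 7 | (3R,6Z,10Z)-17-ethoxy-15-formyl-16-hydroxy-3,7,11-trimethyl-17-oxoheptadeca-6,10-dienoic acid (diastereomer mixture at C15 and C16) | C/C(=C/CC[C@@H](C)CC(=O)O)CC/C=C(/C)CCCC(C=O)C(O)C(=O)OCC
F2 | step 5 | (4R)-3-[(2E)-but-2-enoyl]-4-phenyloxazolidin-2-one | C/C=C/C(=O)N1[C@H](c2ccccc2)COC1=O
F3 | step 5 | (4R)-3-[(3R,6Z,10Z)-15-(1,3-dioxolan-2-yl)-3,7,11-trimethylpentadeca-6,10-dienoyl]-4-phenyloxazolidin-2-one | C/C(=C/CC[C@@H](C)CC(=O)N2[C@H](c3ccccc3)COC2=O)CC/C=C(/C)CCCCC1OCCO1
F4 | step 3 | (7Z)-12-(1,3-dioxolan-2-yl)-8-methyldodec-7-en-3-yn-1-ol | OCCC#CCC/C=C(/C)CCCCC1OCCO1
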